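Time separates the two steps here. At 0.333 min after the first portion, teal already holds J at a quarter of the D charged, which is that whole portion less a little. A molecule of D therefore reaches J quickly and then stands at a slower fork: stay J or leave as E. J at the end is the charge less E, so oak against larch is a comparison of E.

| flask | D | L | Z | temperature | remark | time |
|---|---|---|---|---|---|---|
| teal | 5.0 × 10⁻⁴ M (in portions, 4) | 0.53 equiv | 0.1 mol% | 75 °C | run made earlier; portions every 1.0 min |  |
| grey | 5.0 × 10⁻⁴ M (in portions, 4) | 0.83 equiv | 0.1 mol% | 90 °C | run made earlier; portions every 1.0 min |  |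
| blue | 5.0 × 10⁻⁴ M (in portions, 4) | 0.82 equiv | 0.1 mol% | 75 °C | run made earlier; portions every 1.0 min |  |
| green | 5.0 × 10⁻⁴ M (in portions, 4) | 1 equiv | 0.051 mol% | 90 °C | run made earlier; portions every 1.0 min |  |
| oak | 5.0 × 10⁻⁴ M | 0.670 equiv | 0.05 mol% | 90 °C | everything together at the start | 4.0 min |
| larch | 5.0 × 10⁻⁴ M (in portions, 4) | 1.00 equiv | 0.1 mol% | 90 °C | the portions of D follow each other after 1.0 min, the first at the start | 4.0 min |

- teal (time / min: J / %, E / %): 0.333: 22.7, 0.5; 0.667: 22.0, 2.2; 2.00: 41.8, 7.7; 4.00: 81.5, 17.8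
- grey (time / s: J / %, E / %): 30.0: 22.6, 1.9; 60.0: 20.3, 4.5; 90.0: 40.9, 8.3; 120: 37.5, 12.2
- blue (time / min: J / %, E / %): 1.00: 20.2, 3.4; 2.00: 38.8, 11.5; 3.00: 56.2, 18.4; 4.00: 73.1, 25.7
- green (time / s: J / %, E / %): 15.0: 19.9, 0.3; 40.0: 23.3, 1.2; 80.0: 42.8, 4.4; 120: 41.6, 8.2

(scatter of a reading: 0.5 percentage points)

- the winner by amount of J, in percent of the D charged; "neither" if no more than 2 percentage points parts them (oak / larch / neither)
- how much J is there at the end, in percent of the D charged: oak
- how much J is there at the end, in percent of the D charged: larch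

- for E the Q are counted in
- as a solid, counted per litre of solution: Q
- what was read earlier has a scatter of 0.5 percentage points, one standard deviation
- steps that have been proposed: D + Z -> Z + J; Z + J <-> G; L + G -> Z + E; Q <-> E

Grey shows how E forms. Over equal intervals E gains 2.6 percentage points at a mean J of 21.5%, then 3.9 points at 39.2%. The rate thus rises 1.50 times, less than the 1.82 times of J, which fits part of the catalyst being held as G:

rate of E ∝ Z · L · J/(K + J)

These readings, with their scatter, give roughly 59.8% for K, the amount of J at half the plateau rate. The two amounts to compare are J and K. Larch has 2.99 times the Z·L of oak, but oak's J starts at 1.67 times K.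

My own reckoning scales grey's last rise to oak, with J and L held at their charge, and scales grey's E to larch by L and by blue's growth of 2.23 times after 2.00 min:

oak: E ≈ 19.9%, J ≈ 80.1%

larch: E ≈ 32.8%, J ≈ 67.2%

The forecast, on the ground “E then forms at a rate proportional to Z and L and saturating in J”, says oak, with 83% (78% to 87%) for oak and 65% (59% to 70%) for larch. Both of its figures differ a little from mine.

The flasks give oak: 80.9% in oak and 65.4% in larch.

    D + Z → Z + J (k = 5.30 × 10⁵ M⁻¹ s⁻¹, Ea = 24.0 kJ mol⁻¹)
    Z + J ⇌ G (K = 2300 M⁻¹, k = 67000 M⁻¹ s⁻¹, Ea = 16.0 kJ mol⁻¹, ΔH = −45.0 kJ mol⁻¹)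
    L + G → Z + E (k = 12000 M⁻¹ s⁻¹, Ea = 36.0 kJ mol⁻¹)
    Q ⇌ E, rate k4*(cs4 - [E]) while solid is left; crystals form when [E] > cs4 (solubility = 0.00860 mM, k = 0.210 s⁻¹)
    (constants at 90 °C)

With K, the mean of L·J/(K + J) carries larch to a neighbouring flask, which has 0.17 mol% of Z. The 4 equal portions give a mean fed D of 62.5%, and the mean E, taken as 0.5 of the final E, is subtracted from that and from L. Larch, with E 34.6%, gives 0.356. The neighbour, at its final E, gives 0.296. Scaled by Z, larch's E becomes 58.9%, and the factor 0.834 lowers this to 49.1%. The neighbour ends with E at 48.3% and J at 51.7%.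

The runs come from a simulation with constants of no real substance, noise included.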